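All runs come from a simulation for an exercise; scatter was added.

A small charge, c(substrate) = 0.25 M in the dawn run, gives me the number I carry through these flasks. At its last reading dawn shows 27.1% for Y, the ring per substrate used, that is ring divided by the part of the charge that is no longer substrate; chemists call this the selectivity to ring. I set the zero of its scale by the symmetric case. If an activated form is as likely to close as to catch a second substrate, each such pair of events gives one unit of ring and two units of open dimer, so Y is a third.

| flask | substrate | activator | temperature | remark | time |
|---|---|---|---|---|---|
| dawn | 0.25 M | 0.361 M | 90 °C | run made earlier |  |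
| winter | 0.57 M | 0.361 M | 112 °C | run made earlier |  |
| dusk | 0.38 M | 0.18 M | 90 °C | run made earlier |  |
| epsilon | 0.38 M | 0.361 M | 80 °C |  | 50 h |
| zeta | 0.38 M | 0.361 M |  | at 120 °C until 40 h, from then on at 80 °C | 50 h |
| theta | 0.38 M | 0.361 M | 100 °C |  | 50 h |
| gamma | 0.38 M | 0.361 M | 120 °C |  | 50 h |

| run | time / h | ring / % | substrate / % |
|---|---|---|---|
| dawn | 6.00 | 11 | 31 |
| dawn | 12.0 | 19 | 13 |
| dawn | 20.0 | 22 | 9 |
| dawn | 25.0 | 24 | 6 |
| dawn | 30.0 | 26 | 4 |
| winter | 0.833 | 11 | 44 |
| winter | 2.50 | 13 | 24 |
| winter | 5.00 | 18 | 17 |
| winter | 8.00 | 15 | 15 |
| winter | 10.0 | 18 | 10 |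
| dusk | 6.00 | 6 | 51 |
| dusk | 12.0 | 6 | 39 |
| dusk | 20.0 | 9 | 31 |
| dusk | 25.0 | 7 | 33 |
| dusk | 30.0 | 8 | 29 |

(each reading ± 2 percentage points)

- percent here means substrate units held: one open dimer counts as two
- the numbers in the tables scatter with a standard deviation of 2 percentage points
- candidate steps: substrate + activator -> activated form; activated form -> ring; substrate + activated form -> open dimer; substrate <-> dormant form; ring <-> isomer of the product

* which flask leads in amount of ring, in percent of the substrate charged ("all alike" within 1.5 percentage points) (epsilon / zeta / theta / gamma / all alike)
* how much ring is there at the end, in percent of the substrate charged: epsilon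
* how much ring is there at the end, in percent of the substrate charged: zeta
* how much ring is there at the end, in percent of the substrate charged: theta
* how much ring is there at the end, in percent of the substrate charged: gamma

Now I turn the settings one at a time. By hand, substrate should lower Y as it rises, with the rest held, since closure needs no partner and the dimer step needs a substrate. Winter, at c(substrate) = 0.57 M, reads 20.0%, less than dawn, though winter is hotter as well. By hand, activator should bring substrate into the activated form faster. Dusk has half of dawn's activator and also more substrate than dawn, so two settings differ; at its last reading it shows 11.3%, lower than dawn or winter, with 29% of its substrate still standing. By hand, heat speeds the steps, and Y asks which of them gains more. No two runs differ in temperature alone, so I can say just that winter at 112 °C reads above dusk at 90 °C, with their charges differing too. By hand, time turns more of the substrate left into ring, while the step to the isomer of the product can take ring away. In winter the ring reads 18% at 5.00 h and 18% at 10.0 h, while the substrate reads 17% and then 10%.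

The new flasks stand at 0.38 M, between dawn and winter, so my own reckoning takes the middle of their two values, 23.5%, as Y. Winter reads 90.0% of its substrate used at 10.0 h, at a lower temperature than gamma, so I take that Y as the ring I expect in gamma as well.

The forecast says 18% for epsilon, 22% for zeta, 20% for theta and 21% for gamma, this last within 14% to 29% and under my figure. It names zeta as leader: “Zeta should roughly match gamma, perhaps slightly higher after cooling.”

The flasks give 14.3% in epsilon, 24.3% in zeta, 21.7% in theta and 29.2% in gamma, so gamma leads.

    substrate + activator → activated form (k = 0.0180 /M/min, Ea = 82.0 kJ/mol)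
    activated form → ring (k = 0.00810 /min, Ea = 129 kJ/mol)
    substrate + activated form → open dimer (k = 0.0370 /M/min, Ea = 100 kJ/mol)
    substrate ⇌ dormant form (K = 0.250, k = 0.00290 /min, Ea = 109 kJ/mol, ΔH = 3.00 kJ/mol)
    ring ⇌ isomer of the product (K = 1.40, k = 0.00680 /min, Ea = 105 kJ/mol, ΔH = −16.0 kJ/mol)
    (constants at 100 °C)

Gamma ends 8.2 percentage points above the forecast. Zeta holds 29.2% of ring at 40.0 h and 24.3% at 50.0 h, while its isomer of the product goes from 31.5% to 36.4%. Gamma's Y is 29.2%, above my 23.5%. A neighbour of gamma with c(substrate) = 0.65 M ends with 15.2% of ring and 16% of its substrate left, so its Y is 18.1%.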